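**Retrosynthetic overview**
Atom labels follow the target SMILES: C1 exocyclic CH2; ring B = cycloheptane C2, C3, C4, C5, C6, C9, C26; ring A = cyclopentane C9–C12, C26; C14/C15 = side-chain CH and CH2OAc; ring C = lactone C20–C25. The plan rests on C4–C5, the only ring-B bond between two plain methylenes, which links the gem-dimethyl carbon C6 to the C3–C2 arm away from the fusion carbons C9 and C26.
End game: C2 ketone to methylene (Takai–Lombardo); ring C closed by ozonolysis/reduction of a propenyl group; C14–C20 bond and both centres by Ireland–Claisen rearrangement with chirality transfer from (R)-but-3-en-2-ol.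
Ring B: ring-closing metathesis of the allyl group on carbinol C2 with the vinyl group on C6, then hydroxyl-directed hydrogenation to set the cis fusion at C9.
Ring A is bought as 3-methylcyclopent-2-en-1-one: C12 by asymmetric conjugate vinylation, C6 by vinyl conjugate addition to an isopropylidene ketone, C26 by CBS reduction and Wittig–Still 1,3-transfer.
Order of rings: A (starting material), B (step 15), C (step 26).

Key step: step 15

Remark: C2 forms in step 13 as a mixture of epimers and is drawn without configuration until it becomes sp2 in step 28. TBS = tert-butyldimethylsilyl.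

Step 1
Reactants: 1 3-methylcyclopent-2-en-1-one; 2 ethynyltrimethylsilane
Product: 4 (S)-3-methyl-3-[1-(trimethylsilyl)ethenyl]cyclopentan-1-one, via alane 3 (not isolated)
Conditions: 2, i-Bu2AlH, hexanes/THF, 55 °C; then 1, CuCl2·2H2O (5 mol %), chiral sulfonate-bearing N-heterocyclic carbene L* added as its silver carbene Ag2L*2 (2.5 mol %), THF, −15 °C
Reagents that add atoms: none
Why: Copper-catalysed enantioselective conjugate addition of a silyl-substituted vinylaluminium reagent (from α-selective hydroalumination of the silylalkyne) to a β-methyl cyclic enone is an established way to vinyl-bearing quaternary carbons, and the ligand enantiomer is chosen so that the alkenyl group enters the enone face that makes C12 (S) in this ketone.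

Step 2
Reactants: 4
Product: 5 (S)-3-ethenyl-3-methylcyclopentan-1-one
Conditions: CF3CO2H, CH2Cl2, 0 → 22 °C
Reagents that add atoms: none
Why: Acid-mediated protodesilylation of the vinylsilane replaces silicon by hydrogen and leaves the quaternary centre untouched.

Step 3
Reactants: 5
Product: 6 (R)-3-(2-hydroxyethyl)-3-methylcyclopentan-1-one
Conditions: catecholborane, RhCl(PPh3)3 (2 mol %), THF, 0 °C → rt; then 30 % H2O2, aq. NaOH, 0 °C
Reagents that add atoms: hydrogen peroxide, OO
Why: Rhodium-catalysed hydroboration with catecholborane adds to the terminal alkene in preference to the ketone and puts boron on the terminal carbon, so oxidation should give the primary alcohol (anti-Markovnikov hydroboration–oxidation).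

Step 4
Reactants: 6
Product: 7 (R)-3-[2-(tert-butyldimethylsilyloxy)ethyl]-3-methylcyclopentan-1-one
Conditions: TBSCl, imidazole, DMF, rt
Reagents that add atoms: tert-butyldimethylsilyl chloride, CC(C)(C)[Si](C)(C)Cl
Why: Standard silylation of a primary alcohol.

Step 5
Reactants: 7; 8 acetone
Product: 9 (4R)-4-[2-(TBSO)ethyl]-2-(2-hydroxypropan-2-yl)-4-methylcyclopentan-1-one (both C9 epimers)
Conditions: LiN(i-Pr)2, THF, −78 °C; 8, −78 °C; AcOH quench at −78 °C
Reagents that add atoms: none
Why: Kinetic deprotonation should occur at C9, the α-methylene remote from the quaternary carbon (C11 is neopentyl and shielded), and the lithium enolate adds to acetone in a directed aldol addition; the C9 configuration does not matter because C9 becomes sp2.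

Step 6
Reactants: 9
Product: 11 (4R)-4-[2-(TBSO)ethyl]-4-methyl-2-(propan-2-ylidene)cyclopentan-1-one, via mesylate 10 (not isolated)
Conditions: MsCl, Et3N, DMAP (cat.), CH2Cl2, 0 → 40 °C
Reagents that add atoms: none
Why: Sulfonylation of the tertiary aldol followed by E1cB elimination through the ketone enolate completes the aldol condensation and gives only the conjugated exocyclic enone.

Step 7
Reactants: 11; 12 vinylmagnesium bromide
Product: 13 (4R)-4-[2-(TBSO)ethyl]-4-methyl-2-(2-methylbut-3-en-2-yl)-1-(trimethylsilyloxy)cyclopent-1-ene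
Conditions: CuI (20 mol %), TMSCl, THF, −78 → −30 °C; Et3N, cold aq. NaHCO3 work-up
Reagents that add atoms: chlorotrimethylsilane, C[Si](C)(C)Cl
Why: Copper-catalysed conjugate addition of the vinyl Grignard reagent to the β,β-dimethyl exocyclic enone (the pulegone type of acceptor) builds the quaternary carbon C6 with its vinyl group, and silyl trapping fixes the enolate as the C9=C10 enol ether.

Step 8
Reactants: 13
Product: 14 (4R)-4-[2-(TBSO)ethyl]-4-methyl-2-(2-methylbut-3-en-2-yl)cyclopent-2-en-1-one
Conditions: Pd(OAc)2 (1.1 equiv), MeCN, 40 °C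
Reagents that add atoms: none
Why: Saegusa–Ito oxidation of the regiodefined silyl enol ether: the palladium enolate can only undergo β-hydride elimination toward C26 because C6 carries no hydrogen, which gives the C9=C26 enone.

Step 9
Reactants: 14
Product: 15 (1R,4R)-4-[2-(TBSO)ethyl]-4-methyl-2-(2-methylbut-3-en-2-yl)cyclopent-2-en-1-ol (C10 hydroxyl cis to the C12 methyl)
Conditions: (S)-2-methyl-CBS-oxazaborolidine (20 mol %), catecholborane, toluene, −78 °C
Reagents that add atoms: none
Why: Corey–Bakshi–Shibata reduction, in which the α-tert-alkyl alkene arm is the large group, so the (S)-catalyst should deliver hydride 1,2 to the carbonyl face that makes C10 (R) by reagent control.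

Step 10
Reactants: 15; 16 tributyl(iodomethyl)stannane
Product: 17 (tributylstannyl)methyl ether of 15
Conditions: KH, 18-crown-6 (cat.), THF, 0 °C → rt
Reagents that add atoms: none
Why: Williamson etherification of the potassium alkoxide with the reactive α-stannyl iodide.

Step 11
Reactants: 17
Product: 19 [(1S,5S)-5-[2-(TBSO)ethyl]-5-methyl-2-(2-methylbut-3-en-2-yl)cyclopent-2-en-1-yl]methanol (CH2OH cis to the C12 methyl), via lithiomethyl ether 18 (not isolated)
Conditions: n-BuLi, THF, −78 → −20 °C; aq. NH4Cl
Reagents that add atoms: none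
Why: Wittig–Still [2,3]-sigmatropic rearrangement: tin–lithium exchange gives the α-alkoxymethyllithium, which passes its CH2O unit suprafacially from O10 to C26, so the C10 configuration is relayed to C26 and the alkene moves to C9=C10.

Step 12
Reactants: 19
Product: 20 aldehyde corresponding to 19 (C2 as CHO)
Conditions: Dess–Martin periodinane, NaHCO3, CH2Cl2, 0 °C; used crude
Reagents that add atoms: none
Why: Buffered Dess–Martin oxidation gives the β,γ-unsaturated aldehyde under non-basic conditions that should avoid epimerisation at C26 and alkene migration.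

Step 13
Reactants: 20; 21 allylmagnesium bromide
Product: 22 homoallylic alcohol (C2 carbinol bearing the allyl group; both C2 epimers)
Conditions: Et2O, −78 °C
Reagents that add atoms: none
Why: Allyl Grignard addition through a six-membered transition state is fast even for this hindered aldehyde and should outrun enolisation; the new C2 centre forms as an epimer mixture, which is harmless because C2 becomes sp2 in step 28.

Step 14
Reactants: 22
Product: 23 bis-TBS ether of 22 (cyclopentene triene; metathesis precursor)
Conditions: TBSOTf, 2,6-lutidine, CH2Cl2, −78 → 0 °C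
Reagents that add atoms: tert-butyldimethylsilyl trifluoromethanesulfonate, CC(C)(C)[Si](C)(C)OS(=O)(=O)C(F)(F)F
Why: Silyl triflate silylation of a hindered secondary alcohol.

Step 15
Reactants: 23
Product: 24 hydroazulene diene (C4=C5 and C9=C10 alkenes; C2–OTBS; C12 with CH3 and CH2CH2OTBS; H26 trans to the C12 methyl)
Conditions: second-generation Grubbs catalyst (H2IMes)(PCy3)Cl2Ru=CHPh (5–10 mol %), CH2Cl2 (0.003 M), 40 °C
Reagents that add atoms: none
Why: The ruthenium benzylidene first exchanges with the unhindered allyl terminus to give an alkylidene at C4, which undergoes intramolecular [2+2] cycloaddition with the vinyl group on C6 and cycloreversion, forming C4=C5 and releasing ethene, whose loss drives the reaction. The closest known reaction type is ring-closing olefin metathesis to cycloheptenes with second-generation ruthenium carbenes, including closures onto vinyl groups on quaternary carbons. Ring B (C2, C3, C4, C5, C6, C9, C26) is closed by ring-closing metathesis as a cis-cycloheptene annulated to the preformed cyclopentene. No stereocentre is created; C12 and C26 are spectators and C2 is a silyl ether, so nothing next to C26 can epimerise. The step needs chemoselectivity among three alkenes and cyclisation rather than dimerisation: only the two monosubstituted alkenes are accessible to the catalyst (the trisubstituted C9=C10 alkene beside the quaternary carbon is inert), the two chains sit on adjacent ring atoms with sp2 C9 holding C6 in the ring plane, the gem-dimethyl group favours the folded conformer, and high dilution suppresses intermolecular metathesis.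

Step 16
Reactants: 24
Product: 25 hydroazulene diene alcohol (C15–OH free; C2–OTBS kept)
Conditions: HF·pyridine, pyridine, THF, 0 °C
Reagents that add atoms: none
Why: Selective desilylation: fluoride removes the unhindered primary silyl ether much faster than the secondary one at C2, which sits beside the ring-fusion carbon.

Step 17
Reactants: 25
Product: 26 cis-fused perhydroazulene alcohol (H9 and H26 cis, both trans to the C12 methyl; C2–OTBS; C12 with CH3 and CH2CH2OH)
Conditions: [Ir(cod)(PCy3)(py)]PF6 (10 mol %), H2 (10 bar), CH2Cl2, rt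
Reagents that add atoms: none
Why: Hydroxyl-directed homogeneous hydrogenation (Crabtree catalyst): the C15 hydroxyl, on the face of C12 opposite the methyl group, binds iridium and delivers hydrogen to that face of C9=C10, which is also the convex face away from the C2 silyl ether, so H9 should end cis to H26; the disubstituted C4=C5 alkene is reduced as well.

Step 18
Reactants: 26
Product: 27 carboxylic acid (C15 as CO2H; otherwise as 26)
Conditions: TEMPO (20 mol %), PhI(OAc)2 (2.5 equiv), MeCN/H2O, rt
Reagents that add atoms: water, O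
Why: Oxoammonium oxidation of the primary alcohol to the aldehyde, hydration and a second oxidation give the acid under near-neutral conditions that spare the silyl ether.

Step 19
Reactants: 28 tert-butyl(but-3-en-1-yloxy)dimethylsilane; 29 (R)-but-3-en-2-ol
Product: 30 (2R,3E)-6-(tert-butyldimethylsilyloxy)hex-3-en-2-ol
Conditions: second-generation Hoveyda–Grubbs catalyst (H2IMes)Cl2Ru(=CH-C6H4-2-O-i-Pr) (3 mol %), 28 (3 equiv), CH2Cl2, 40 °C
Reagents that add atoms: none
Why: Olefin cross-metathesis between a secondary allylic alcohol and an unhindered terminal alkene should give the (E)-alkene and does not touch the carbinol centre.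

Step 20
Reactants: 27; 30
Product: 31 ester of acid 27 with allylic alcohol 30
Conditions: EDC·HCl, DMAP, CH2Cl2, rt
Reagents that add atoms: none
Why: Steglich-type carbodiimide esterification.

Step 21
Reactants: 31
Product: 33 γ,δ-unsaturated acid (C15 CO2H; C14 and C20 set; C20 bearing CH2CH2OTBS and an (E)-propenyl group), via silyl ketene acetal 32 (not isolated)
Conditions: LiN(i-Pr)2, THF, −78 °C; TMSCl/Et3N; −78 °C → rt, then 50 °C; aq. citric acid work-up
Reagents that add atoms: none
Why: Ireland–Claisen rearrangement: kinetic deprotonation gives the enolate with C12 cis to the allylic oxygen, and the chair transition state with the carbinol methyl and the (E)-alkene substituent both equatorial transfers the (R)-carbinol configuration to C14 and C20 while forming the congested C14–C20 bond intramolecularly.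

Step 22
Reactants: 33
Product: 34 primary alcohol (C15 as CH2OH)
Conditions: LiAlH4, THF, 0 °C → rt
Reagents that add atoms: none
Why: Hydride reduction of the carboxylic acid; silyl ethers and the isolated alkene are inert.

Step 23
Reactants: 34
Product: 35 acetate (C15–OAc)
Conditions: Ac2O, pyridine, DMAP (cat.), CH2Cl2, rt
Reagents that add atoms: acetic anhydride, CC(=O)OC(C)=O
Why: Standard acetylation of a primary alcohol.

Step 24
Reactants: 35
Product: 36 primary alcohol (C23–OH free; C2–OTBS kept)
Conditions: HF·pyridine, pyridine, THF, 0 °C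
Reagents that add atoms: none
Why: Selective desilylation of the primary silyl ether in the presence of the hindered secondary one, as in step 16; the acetate is stable to buffered fluoride.

Step 25
Reactants: 36
Product: 37 carboxylic acid (C23 as CO2H)
Conditions: TEMPO (20 mol %), PhI(OAc)2 (2.5 equiv), MeCN/H2O, rt
Reagents that add atoms: water, O
Why: Oxoammonium oxidation of the primary alcohol to the acid, which tolerates the disubstituted alkene, the acetate and the silyl ether.

Step 26
Reactants: 37
Product: 40 lactone acetate (ring C closed; C2–OTBS), via aldehyde acid 38 (not isolated), via hydroxy acid 39 (not isolated)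
Conditions: O3, CH2Cl2/MeOH, −78 °C; NaBH4, −78 → 0 °C; then 1 M HCl to pH 3, rt
Reagents that add atoms: ozone, [O-][O+]=O
Why: Ozonolysis cleaves the only alkene to the C21 aldehyde, borohydride reduces it at low temperature without touching the acetate, and the γ-hydroxy acid closes to the five-membered lactone on acidification (C20 is not affected).

Step 27
Reactants: 40
Product: 41 hydroxy lactone acetate (C2–OH)
Conditions: 48 % aq. HF, MeCN, rt
Reagents that add atoms: none
Why: Acidic fluoride removes the hindered secondary silyl ether, and the lactone and acetate are stable to these conditions.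

Step 28
Reactants: 41
Product: 42 keto lactone acetate (C2 ketone)
Conditions: Dess–Martin periodinane, NaHCO3, CH2Cl2, rt
Reagents that add atoms: none
Why: Dess–Martin oxidation under buffered, non-basic conditions converts both C2 epimers into one ketone without epimerising C26.

Step 29
Reactants: 42
Product: 43 target, (2R)-2-[(1R,3aR,8aS)-1,4,4-trimethyl-8-methylidenedecahydroazulen-1-yl]-2-[(3R)-5-oxooxolan-3-yl]ethyl acetate
Conditions: Zn, CH2Br2, TiCl4, THF/CH2Cl2, 0 °C → rt
Reagents that add atoms: dibromomethane, BrCBr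
Why: Takai–Lombardo methylenation is non-basic and selective for ketones over esters and lactones, so the hindered, enolisable C2 ketone should be converted without epimerisation at C26.

**Compound list**
1 | 3-methylcyclopent-2-en-1-one | CC1=CC(=O)CC1 | starting material
2 | ethynyltrimethylsilane | C#C[Si](C)(C)C | starting material
3 | diisobutyl[1-(trimethylsilyl)ethenyl]alumane | C=C([Si](C)(C)C)[Al](CC(C)C)CC(C)C | intermediate (not isolated)
4 | (S)-3-methyl-3-[1-(trimethylsilyl)ethenyl]cyclopentan-1-one | O=C1C[C@@](C)(C(=C)[Si](C)(C)C)CC1 | intermediate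
5 | (S)-3-ethenyl-3-methylcyclopentan-1-one | O=C1C[C@@](C)(C=C)CC1 | intermediate
6 | (R)-3-(2-hydroxyethyl)-3-methylcyclopentan-1-one | O=C1C[C@@](C)(CCO)CC1 | intermediate
7 | (R)-3-[2-(tert-butyldimethylsilyloxy)ethyl]-3-methylcyclopentan-1-one | O=C1C[C@@](C)(CCO[Si](C)(C)C(C)(C)C)CC1 | intermediate
8 | acetone | CC(C)=O | starting material
9 | (4R)-4-[2-(TBSO)ethyl]-2-(2-hydroxypropan-2-yl)-4-methylcyclopentan-1-one, C9 epimers | O=C1C[C@@](C)(CCO[Si](C)(C)C(C)(C)C)CC1C(C)(C)O | intermediate
10 | tertiary methanesulfonate of 9 | O=C1C[C@@](C)(CCO[Si](C)(C)C(C)(C)C)CC1C(C)(C)OS(C)(=O)=O | intermediate (not isolated)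
11 | (4R)-4-[2-(TBSO)ethyl]-4-methyl-2-(propan-2-ylidene)cyclopentan-1-one | O=C1C[C@@](C)(CCO[Si](C)(C)C(C)(C)C)CC1=C(C)C | intermediate
12 | vinylmagnesium bromide | C=C[Mg]Br | starting material
13 | (4R)-4-[2-(TBSO)ethyl]-4-methyl-2-(2-methylbut-3-en-2-yl)-1-(trimethylsilyloxy)cyclopent-1-ene | C=CC(C)(C)C1=C(O[Si](C)(C)C)C[C@@](C)(CCO[Si](C)(C)C(C)(C)C)C1 | intermediate
14 | (4R)-4-[2-(TBSO)ethyl]-4-methyl-2-(2-methylbut-3-en-2-yl)cyclopent-2-en-1-one | C=CC(C)(C)C1=C[C@](C)(CCO[Si](C)(C)C(C)(C)C)CC1=O | intermediate
15 | (1R,4R)-4-[2-(TBSO)ethyl]-4-methyl-2-(2-methylbut-3-en-2-yl)cyclopent-2-en-1-ol | C=CC(C)(C)C1=C[C@](C)(CCO[Si](C)(C)C(C)(C)C)C[C@H]1O | intermediate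
16 | tributyl(iodomethyl)stannane | CCCC[Sn](CCCC)(CCCC)CI | starting material
17 | (tributylstannyl)methyl ether of 15 | C=CC(C)(C)C1=C[C@](C)(CCO[Si](C)(C)C(C)(C)C)C[C@H]1OC[Sn](CCCC)(CCCC)CCCC | intermediate
18 | lithiomethyl ether of 15 | C=CC(C)(C)C1=C[C@](C)(CCO[Si](C)(C)C(C)(C)C)C[C@H]1OC[Li] | intermediate (not isolated)
19 | [(1S,5S)-5-[2-(TBSO)ethyl]-5-methyl-2-(2-methylbut-3-en-2-yl)cyclopent-2-en-1-yl]methanol | C=CC(C)(C)C1=CC[C@@](C)(CCO[Si](C)(C)C(C)(C)C)[C@@H]1CO | intermediate
20 | aldehyde from 19 (cyclopent-2-ene-1-carbaldehyde) | C=CC(C)(C)C1=CC[C@@](C)(CCO[Si](C)(C)C(C)(C)C)[C@@H]1C=O | intermediate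
21 | allylmagnesium bromide | C=CC[Mg]Br | starting material
22 | homoallylic alcohol, 1-(cyclopentenyl)but-3-en-1-ol, C2 epimers | C=CC(C)(C)C1=CC[C@@](C)(CCO[Si](C)(C)C(C)(C)C)[C@@H]1C(O)CC=C | intermediate
23 | bis-TBS ether of 22 (metathesis precursor) | C=CC(C)(C)C1=CC[C@@](C)(CCO[Si](C)(C)C(C)(C)C)[C@@H]1C(O[Si](C)(C)C(C)(C)C)CC=C | intermediate
24 | hydroazulene diene (metathesis product) | CC(C)(C)[Si](C)(C)OC1CC=CC(C)(C)C2=CC[C@@](C)(CCO[Si](C)(C)C(C)(C)C)[C@H]12 | intermediate
25 | hydroazulene diene with free C15–OH | CC(C)(C)[Si](C)(C)OC1CC=CC(C)(C)C2=CC[C@@](C)(CCO)[C@H]12 | intermediate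
26 | cis-fused perhydroazulene alcohol | CC(C)(C)[Si](C)(C)OC1CCCC(C)(C)[C@@H]2CC[C@@](C)(CCO)[C@H]12 | intermediate
27 | cis-fused perhydroazulene acetic acid (C15 CO2H) | CC(C)(C)[Si](C)(C)OC1CCCC(C)(C)[C@@H]2CC[C@@](C)(CC(=O)O)[C@H]12 | intermediate
28 | tert-butyl(but-3-en-1-yloxy)dimethylsilane | C=CCCO[Si](C)(C)C(C)(C)C | starting material
29 | (R)-but-3-en-2-ol | C[C@@H](O)C=C | starting material
30 | (2R,3E)-6-(tert-butyldimethylsilyloxy)hex-3-en-2-ol | C[C@@H](O)/C=C/CCO[Si](C)(C)C(C)(C)C | intermediate
31 | ester of 27 with 30 | CC(C)(C)[Si](C)(C)OC1CCCC(C)(C)[C@@H]2CC[C@@](C)(CC(=O)O[C@H](C)/C=C/CCO[Si](C)(C)C(C)(C)C)[C@H]12 | intermediate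
32 | trimethylsilyl ketene acetal of 31 (C12 cis to the allylic oxygen) | CC(C)(C)[Si](C)(C)OC1CCCC(C)(C)[C@@H]2CC[C@@](C)(/C=C(/O[Si](C)(C)C)O[C@H](C)/C=C/CCO[Si](C)(C)C(C)(C)C)[C@H]12 | intermediate (not isolated)
33 | rearranged acid (C15 CO2H; C20 with CH2CH2OTBS and (E)-propenyl) | CC(C)(C)[Si](C)(C)OC1CCCC(C)(C)[C@@H]2CC[C@@](C)([C@H](C(=O)O)[C@@H](CCO[Si](C)(C)C(C)(C)C)/C=C/C)[C@H]12 | intermediate
34 | primary alcohol (C15 CH2OH) | CC(C)(C)[Si](C)(C)OC1CCCC(C)(C)[C@@H]2CC[C@@](C)([C@H](CO)[C@@H](CCO[Si](C)(C)C(C)(C)C)/C=C/C)[C@H]12 | intermediate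
35 | acetate (C15–OAc) | CC(C)(C)[Si](C)(C)OC1CCCC(C)(C)[C@@H]2CC[C@@](C)([C@H](COC(C)=O)[C@@H](CCO[Si](C)(C)C(C)(C)C)/C=C/C)[C@H]12 | intermediate
36 | acetate with free C23–OH | CC(C)(C)[Si](C)(C)OC1CCCC(C)(C)[C@@H]2CC[C@@](C)([C@H](COC(C)=O)[C@@H](CCO)/C=C/C)[C@H]12 | intermediate
37 | acetate acid (C23 CO2H) | CC(C)(C)[Si](C)(C)OC1CCCC(C)(C)[C@@H]2CC[C@@](C)([C@H](COC(C)=O)[C@@H](CC(=O)O)/C=C/C)[C@H]12 | intermediate
38 | aldehyde acid (C21 CHO) | CC(C)(C)[Si](C)(C)OC1CCCC(C)(C)[C@@H]2CC[C@@](C)([C@H](COC(C)=O)[C@@H](CC(=O)O)C=O)[C@H]12 | intermediate (not isolated)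
39 | hydroxy acid (C21 CH2OH) | CC(C)(C)[Si](C)(C)OC1CCCC(C)(C)[C@@H]2CC[C@@](C)([C@H](COC(C)=O)[C@@H](CC(=O)O)CO)[C@H]12 | intermediate (not isolated)
40 | lactone acetate, C2–OTBS | CC(C)(C)[Si](C)(C)OC1CCCC(C)(C)[C@@H]2CC[C@@](C)([C@H](COC(C)=O)[C@@H]3COC(=O)C3)[C@H]12 | intermediate
41 | hydroxy lactone acetate, C2–OH | OC1CCCC(C)(C)[C@@H]2CC[C@@](C)([C@H](COC(C)=O)[C@@H]3COC(=O)C3)[C@H]12 | intermediate
42 | keto lactone acetate, C2 ketone | O=C1CCCC(C)(C)[C@@H]2CC[C@@](C)([C@H](COC(C)=O)[C@@H]3COC(=O)C3)[C@H]12 | intermediate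
43 | (2R)-2-[(1R,3aR,8aS)-1,4,4-trimethyl-8-methylidenedecahydroazulen-1-yl]-2-[(3R)-5-oxooxolan-3-yl]ethyl acetate | C=C1CCCC(C)(C)[C@@H]2CC[C@@](C)([C@H](COC(C)=O)[C@@H]3COC(=O)C3)[C@H]12 | target

**Step count**
Total: 29 steps. Longest linear sequence: 28 steps (steps 1–18 and 20–29).

**Steps most likely to fail**

Step 21 (Ireland–Claisen). The very hindered ester may enolise with poor geometric control, or the rearrangement may leak through a boat transition state, so that stereocontrol at C14 and C20 erodes. The fallback sets out from 27 and comes back at 40. Acid 27 is converted with pivaloyl chloride/Et3N and lithiated (R)-4-benzyloxazolidin-2-one into the N-acyl oxazolidinone F1. Its sodium enolate (NaN(SiMe3)2, THF, −78 °C) is added to furan-2(5H)-one in an auxiliary-controlled Michael addition to give the lactone imide F2; the benzyl group shields one enolate face and fixes C14, and a C20 epimer, if formed, is removed by chromatography. LiSEt exchanges the auxiliary for the ethyl thioester F3 without opening the lactone. Fukuyama reduction (Et3SiH, palladium on carbon, acetone) gives the aldehyde F4, NaBH4 at −20 °C gives the lactone alcohol F5, and acetylation (Ac2O, pyridine) gives 40.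

Step 11 (Wittig–Still). The α-alkoxymethyllithium may undergo a [1,2]-shift or be protonated instead of reaching the congested C26 beside the quaternary carbon. The fallback sets out from 14 and comes back at 19. Enone 14 is reduced with the (R)-configured CBS catalyst and catecholborane to the C10-epimeric allylic alcohol F6, which is esterified (picolinic acid, DCC, DMAP) to the picolinate F7. Copper-mediated anti-selective SN2′ substitution with (i-PrO)Me2SiCH2MgCl (CuBr·SMe2, THF, −40 °C) brings the silylmethyl group to C26 on the face opposite the leaving group and gives the allyl-transposed silane F8. Tamao oxidation (H2O2, KF, KHCO3) gives 19.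

Step 17 (directed hydrogenation). Hydrogen may be delivered to the wrong face of C9=C10, or reduction of this hindered trisubstituted alkene may stall under hydroxyl direction. The fallback sets out from 24 and comes back at 26. It replaces hydroxyl direction by steric approach control on the fully silylated diene and reverses the order of the two steps. Diene 24 is hydrogenated over PtO2 (H2, 60 bar, EtOAc), where the C2 silyl ether and the C12 methyl group shield the face that would give the trans fusion, to give the saturated bis-silyl ether F9. Selective primary desilylation (HF·pyridine, pyridine, THF, 0 °C) gives 26.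

Further compounds
F1 | step 21 | N-acyl (R)-4-benzyloxazolidin-2-one of acid 27 | CC(C)(C)[Si](C)(C)OC1CCCC(C)(C)[C@@H]2CC[C@@](C)(CC(=O)N3[C@H](Cc4ccccc4)COC3=O)[C@H]12
F2 | step 21 | Michael adduct, lactone imide | CC(C)(C)[Si](C)(C)OC1CCCC(C)(C)[C@@H]2CC[C@@](C)([C@H](C(=O)N3[C@H](Cc4ccccc4)COC3=O)[C@@H]5COC(=O)C5)[C@H]12
F3 | step 21 | lactone S-ethyl thioester | CC(C)(C)[Si](C)(C)OC1CCCC(C)(C)[C@@H]2CC[C@@](C)([C@H](C(=O)SCC)[C@@H]3COC(=O)C3)[C@H]12
F4 | step 21 | lactone aldehyde (C15 CHO) | CC(C)(C)[Si](C)(C)OC1CCCC(C)(C)[C@@H]2CC[C@@](C)([C@H](C=O)[C@@H]3COC(=O)C3)[C@H]12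
F5 | step 21 | lactone alcohol (C15 CH2OH) | CC(C)(C)[Si](C)(C)OC1CCCC(C)(C)[C@@H]2CC[C@@](C)([C@H](CO)[C@@H]3COC(=O)C3)[C@H]12
F6 | step 11 | (1S,4R)-allylic alcohol, C10 epimer of 15 | C=CC(C)(C)C1=C[C@](C)(CCO[Si](C)(C)C(C)(C)C)C[C@@H]1O
F7 | step 11 | picolinate of F6 | C=CC(C)(C)C1=C[C@](C)(CCO[Si](C)(C)C(C)(C)C)C[C@@H]1OC(=O)c2ccccn2
F8 | step 11 | C26 (isopropoxydimethylsilyl)methyl cyclopentene | C=CC(C)(C)C1=CC[C@@](C)(CCO[Si](C)(C)C(C)(C)C)[C@@H]1C[Si](C)(C)OC(C)C
F9 | step 17 | cis-fused perhydroazulene bis-TBS ether | CC(C)(C)[Si](C)(C)OC1CCCC(C)(C)[C@@H]2CC[C@@](C)(CCO[Si](C)(C)C(C)(C)C)[C@H]12
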